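Readings and results were computed on assumed constants, and the scatter is random.

The ratio of Z to D charged in this flask is 1.10, above one, which promises the end of D if each D takes one Z. The dawn run, which is this same flask followed so far, says otherwise.

| setting | dawn | winter | flask |
|---|---|---|---|
| D | 0.30 M | 0.30 M | 0.30 M |
| Z | 0.33 M | 0.33 M | 0.330 M |
| temperature | 50 °C | 45 °C | 50 °C |
| remark | the very flask that is asked about, followed so far | run made earlier |  |
| time |  |  | 25 h |

| run | time / h | G / % | D / % |
|---|---|---|---|
| dawn | 2.00 | 14.5 | 37.2 |
| dawn | 5.00 | 16.3 | 28.6 |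
| dawn | 10.0 | 16.6 | 27.8 |
| dawn | 15.0 | 16.1 | 26.4 |
| winter | 2.00 | 12.3 | 45.5 |
| winter | 5.00 | 14.9 | 32.4 |
| winter | 10.0 | 16.4 | 28.6 |
| winter | 15.0 | 16.0 | 27.4 |

(standard deviation of a reading: 0.5 percentage points)

- G taken out counts as made
- the numbers in the tables scatter with a standard deviation of 0.5 percentage points
- additions bring no volume worth counting

- epsilon: at 25 h raise the temperature by 25 K, then wait 2.0 d
- eta: at 25 h take out 90% of the G then present, then wait 2.0 d
- beta: change nothing and wait 2.0 d more
- gamma: at 25 h add Z, 50.0% of the amount charged, then wait 2.0 d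

1. G, in percent of the D first charged, at 25 h
2. which option adds most G ("none" when 2 percentage points or less is all one gets) (epsilon / eta / beta / gamma / none)
3. G present, with what was taken out counted in, in percent of the D first charged, after epsilon
4. G present, with what was taken out counted in, in percent of the D first charged, after gamma

Going round once more, the last dawn reading of D is put back in. If Z has stopped the reaction, each D consumed cost w = 1.49 Z. The winter run, with 45.5% of D at 2.00 h against 37.2% in the dawn run, gives 1.52.

Folding the charges into one number gives the cover, c(Z) charged divided by w times c(D) charged, here 0.736. Below one, it reads as the share of D that the Z charge can consume, and Z is then the limiting reagent.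

One number is not enough, since the cover says where D stops but not how much G appears. That takes a second number. G has stood near 16.3% since 5.00 h, so the share of consumed D that becomes G is s = 0.222.

This reckoning therefore puts G at 16.3% at 25 h. Epsilon, eta and beta add no Z, so they leave the cover and G where they are. Gamma lifts the cover to 1.10, above one, so this reckoning, which takes the added Z to be spent at the same w, puts G at s itself, 22.2%.

The forecast gives 16.4% now, gamma as the best option, 16.4% after epsilon and 22.2% after gamma, and says of the stall: “That points to a spent reagent rather than an equilibrium.”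

The flask gives 16.3% at 25 h, 16.3% after epsilon and 21.5% after gamma, so gamma is best, with a gain of 5.2 percentage points.

    D + Z → G (k = 0.0120 M⁻¹ min⁻¹, Ea = 79.0 kJ mol⁻¹)
    D + Z → E (k = 0.0414 M⁻¹ min⁻¹, Ea = 70.0 kJ mol⁻¹)
    Z + E → J (k = 0.0654 M⁻¹ min⁻¹, Ea = 72.0 kJ mol⁻¹)
    Z + E ⇌ L (K = 100 M⁻¹, k = 0.0222 M⁻¹ min⁻¹, Ea = 78.0 kJ mol⁻¹, ΔH = 3.00 kJ mol⁻¹)
    L → Q (k = 0.00746 min⁻¹, Ea = 95.0 kJ mol⁻¹)
    Q → X (k = 0.00206 min⁻¹, Ea = 112 kJ mol⁻¹)
    J → X (k = 0.00180 min⁻¹, Ea = 95.0 kJ mol⁻¹)
    (constants at 50 °C)

The loss of D + Z to E is the main reason why G stands at 16.3% in this flask at 25 h: the run without that step reaches 88.7%. At its cover of 0.736, the flask has 0% of its Z free and 27.4% of its D left at 25.0 h. A neighbour flask charged with 0.18 M of D has a cover of 1.23, so s puts its G at 22.2%. That neighbour holds 22.1% of G, with 1.56% of its D left at 25.0 h.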